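**Strategy.** Everything rests on opening the six-membered carbocycle at the C5–C6 bond by a retro-aldol disconnection. The key step exploits the β-hydroxy ketone C1(=O)–C6–C5(OH) and the cis C2=C3 alkene of the cyclohexenone ring. An open-chain (Z)-enedione carrying a β-keto allyl ester, allyl (Z)-3,7-dioxohexacos-4-enoate, is folded by its cis alkene so that the doubly activated methylene can add to the C7 ketone. Under a chiral amine–squaramide this one operation closes the ring and sets the lone stereocentre, C5 (S). The precursor is released only at the last moment, by double oxidation of a protecting-group-free (Z)-ene-diol. Neutral deallylation–decarboxylation finishes the synthesis.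

Key step: step 6

Assumption: icosanal is taken as a purchasable aldehyde; the carbinol centres that are oxidized later and the epimerizable ester-bearing ring carbon are carried as mixtures, and the sense of induction in step 6 is fixed by choosing between the quinidine- and quinine-derived catalyst.

Step 1
Reactants: 1 icosanal; 2 propargyl bromide
Product: 4 tricos-1-yn-4-ol (racemic), via allenylzinc bromide 3 (not isolated)
Conditions: activated Zn dust (1.5 equiv), THF, 0 °C → rt; 1 M HCl work-up
Reagents that add atoms: none
Why: Barbier-type propargylation, in which zinc inserts into the bromide and the allenylzinc species adds to the aldehyde through a cyclic SE2′ transition state to give the homopropargylic alcohol; the carbinol configuration is irrelevant because this carbon becomes a ketone in step 5.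

Step 2
Reactants: 4 tricos-1-yn-4-ol
Product: 7 5-hydroxytetracos-2-ynal (racemic), via dilithium alkoxide acetylide 5 (not isolated), via dilithium hemiaminal alkoxide 6 (not isolated)
Conditions: n-BuLi (2.05 equiv), THF, −78 → −20 °C; DMF (3 equiv), −78 → 0 °C; inverse quench into cold 1 M HCl/MTBE; used crude
Reagents that add atoms: N,N-dimethylformamide (DMF), CN(C)C=O
Why: Acetylide formylation, in which only the carbon terminus of the alkoxide–acetylide dianion attacks DMF and the tetrahedral adduct survives until the acidic inverse quench, which releases the ynal and holds dimethylamine as its salt so that it cannot add to the triple bond.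

Step 3
Reactants: 7 5-hydroxytetracos-2-ynal; 8 allyl acetate
Product: 10 allyl 3,7-dihydroxyhexacos-4-ynoate (mixture of diastereomers), via lithium enolate of allyl acetate 9 (not isolated)
Conditions: lithium diisopropylamide (LDA, commercial solution, 2.3 equiv), 8 (2.3 equiv), THF, −78 °C; then 7, −78 °C; AcOH quench at −78 °C
Reagents that add atoms: none
Why: Lithium ester-enolate aldol addition, 1,2 to the ynal at low temperature (one extra equivalent of enolate is spent on the free hydroxyl); the diastereomer mixture is of no consequence since both carbinols are oxidized in step 5.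

Step 4
Reactants: 10 allyl 3,7-dihydroxyhexacos-4-ynoate
Product: 11 allyl (Z)-3,7-dihydroxyhexacos-4-enoate (mixture of diastereomers)
Conditions: H2 (1 atm), Lindlar catalyst (Pd on CaCO3 poisoned with Pb(OAc)2), quinoline, EtOAc, rt; stopped after 1 equiv H2
Reagents that add atoms: none
Why: Lindlar semi-hydrogenation delivers both hydrogens to one face of the alkyne and so sets the (Z)-C4=C5 geometry, and the poisoned catalyst should reduce the alkyne far faster than the monosubstituted alkene of the allyl ester.

Step 5
Reactants: 11 allyl (Z)-3,7-dihydroxyhexacos-4-enoate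
Product: 13 allyl (Z)-3,7-dioxohexacos-4-enoate, via allyl (Z)-7-hydroxy-3-oxohexacos-4-enoate 12 (not isolated)
Conditions: Dess–Martin periodinane (2.5 equiv), NaHCO3 (10 equiv), CH2Cl2, 0 °C → rt; cold aq. Na2S2O3/NaHCO3 wash; used at once
Reagents that add atoms: none
Why: Buffered Dess–Martin oxidation of both secondary carbinols, a reagent that converts (Z)-allylic alcohols into (Z)-enones and β-hydroxy esters into β-keto esters without base; the allylic carbinol should go first and the transient hydroxy enone 12 should be consumed by the excess oxidant before its lactol can lose water.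

Step 6
Reactants: 13 allyl (Z)-3,7-dioxohexacos-4-enoate
Product: 14 allyl (2S)-2-hydroxy-2-nonadecyl-6-oxocyclohex-4-ene-1-carboxylate (mixture of C1 epimers and enol form)
Conditions: quinidine- or quinine-derived 9-epi-squaramide 3-{[3,5-bis(trifluoromethyl)phenyl]amino}-4-[(6′-methoxycinchonan-9-yl)amino]cyclobut-3-ene-1,2-dione (10 mol %; the pseudoenantiomer that gives the (S)-carbinol), toluene/CH2Cl2, 0.02 M, −40 °C; cold filtration through a short silica pad, no aqueous acid or base
Reagents that add atoms: none
Why: Proposed new method: the quinuclidine nitrogen should deprotonate the C2 methylene of the β-keto ester, by far the most acidic C–H of 13, while the two squaramide N–H bonds hydrogen-bond the C7 carbonyl, so that the ion-paired enolate carbon adds to C7 and forms the ring bond C5–C6 of the target before the proton returns to the tertiary alkoxide. The closest known reactions are the base-mediated intramolecular aldol closures of poly-β-carbonyl chains that run on to resorcylates and salicylates, and amine–squaramide-catalysed aldol additions of 1,3-dicarbonyl compounds to activated ketones; an enantioselective closure onto an unactivated dialkyl ketone that halts at the ketol has no direct precedent. The six-membered ring closes by 6-exo-trig attack on the C7 carbonyl, which is 6-(enolendo) for the C2=C3 ketone enolate (enolexo only if the ester enolate form is counted), a mode that is allowed. The carbinol centre (chain C7, ring C5) is set by the catalyst alone, which has to select one of the two enantiomeric half-chair ion pairs of the achiral substrate; the catalyst pseudoenantiomer that furnishes (2S)-14 is chosen by trial, and the second new centre at the ester-bearing carbon is epimerizable and disappears in step 7. Chemoselectivity for C2 over C6 and C8 follows from the acidity gap between the β-keto ester and the simple ketone α-positions, the (Z)-C4=C5 alkene places C2 next to C7, and high dilution disfavours intermolecular conjugate addition. Low temperature, an aprotic medium and a neutral isolation are required so that the ketol neither reverts by retro-aldol cleavage nor loses water towards allyl 6-nonadecylsalicylate.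

Step 7
Reactants: 14 allyl (2S)-2-hydroxy-2-nonadecyl-6-oxocyclohex-4-ene-1-carboxylate
Product: 16 (S)-5-hydroxy-5-nonadecylcyclohex-2-en-1-one, via (2S)-2-hydroxy-2-nonadecyl-6-oxocyclohex-4-ene-1-carboxylic acid 15 (not isolated)
Conditions: Pd(PPh3)4 (5 mol %), morpholine (5 equiv), THF, 0 °C → rt; pH 7 phosphate buffer work-up
Reagents that add atoms: none
Why: Tsuji–Trost deallylation, in which zerovalent palladium ionizes the allyl ester, morpholine takes up the allyl fragment and the freed β-keto acid loses CO2 at room temperature through the usual cyclic transition state; the quaternary carbinol centre is not touched and should keep its configuration.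

**Compound list**

1 | icosanal | CCCCCCCCCCCCCCCCCCCC=O | starting material
2 | propargyl bromide (3-bromoprop-1-yne) | C#CCBr | starting material
3 | allenylzinc bromide (bromo(propa-1,2-dien-1-yl)zinc) | C=C=C[Zn]Br | intermediate (not isolated)
4 | tricos-1-yn-4-ol, racemic | CCCCCCCCCCCCCCCCCCCC(O)CC#C | intermediate
5 | dilithium salt of 4 (lithium alkoxide at C4, lithium acetylide at C1) | CCCCCCCCCCCCCCCCCCCC(O[Li])CC#C[Li] | intermediate (not isolated)
6 | dilithium 1-(dimethylamino)tetracos-2-yne-1,5-diolate | CCCCCCCCCCCCCCCCCCCC(O[Li])CC#CC(O[Li])N(C)C | intermediate (not isolated)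
7 | 5-hydroxytetracos-2-ynal, racemic | CCCCCCCCCCCCCCCCCCCC(O)CC#CC=O | intermediate
8 | allyl acetate | CC(=O)OCC=C | starting material
9 | lithium enolate of allyl acetate (lithium 1-(allyloxy)ethen-1-olate) | C=C(O[Li])OCC=C | intermediate (not isolated)
10 | allyl 3,7-dihydroxyhexacos-4-ynoate, mixture of diastereomers | CCCCCCCCCCCCCCCCCCCC(O)CC#CC(O)CC(=O)OCC=C | intermediate
11 | allyl (Z)-3,7-dihydroxyhexacos-4-enoate, mixture of diastereomers | CCCCCCCCCCCCCCCCCCCC(O)C/C=C\C(O)CC(=O)OCC=C | intermediate
12 | allyl (Z)-7-hydroxy-3-oxohexacos-4-enoate, racemic | CCCCCCCCCCCCCCCCCCCC(O)C/C=C\C(=O)CC(=O)OCC=C | intermediate (not isolated)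
13 | allyl (Z)-3,7-dioxohexacos-4-enoate | CCCCCCCCCCCCCCCCCCCC(=O)C/C=C\C(=O)CC(=O)OCC=C | intermediate
14 | allyl (2S)-2-hydroxy-2-nonadecyl-6-oxocyclohex-4-ene-1-carboxylate, C1 unassigned | CCCCCCCCCCCCCCCCCCC[C@]1(O)CC=CC(=O)C1C(=O)OCC=C | intermediate
15 | (2S)-2-hydroxy-2-nonadecyl-6-oxocyclohex-4-ene-1-carboxylic acid, C1 unassigned | CCCCCCCCCCCCCCCCCCC[C@]1(O)CC=CC(=O)C1C(=O)O | intermediate (not isolated)
16 | (S)-5-hydroxy-5-nonadecylcyclohex-2-en-1-one | CCCCCCCCCCCCCCCCCCC[C@]1(O)CC=CC(=O)C1 | target

Total step count: 7. Longest linear sequence: 7 (steps 1 to 7).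

**Steps most likely to fail**

Step 6 (the step that rests on an unprecedented method). What may go wrong: poor facial discrimination at the C7 carbonyl, retro-aldol equilibration that erodes the enantiomeric purity, loss of water with aromatization, or intermolecular conjugate addition. The fallback uses known chemistry, builds the ring first and installs the carbinol by catalyst-controlled conjugate borylation. It sets out from alkynediol 10 and comes back to the route at the target 16.
- Exhaustive hydrogenation of 10 (H2, Pd on carbon, EtOAc) should saturate the alkyne and the allyl group and give propyl 3,7-dihydroxyhexacosanoate F1.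
- Dess–Martin oxidation should give propyl 3,7-dioxohexacosanoate F2.
- Intramolecular Knoevenagel condensation (piperidinium acetate, toluene, water separator) should close propyl 2-nonadecyl-6-oxocyclohex-1-ene-1-carboxylate F3; the doubly activated methylene fixes the regiochemistry.
- Ester hydrolysis with decarboxylation (aq. H2SO4/AcOH, reflux) should give 3-nonadecylcyclohex-2-en-1-one F4.
- Copper-catalysed enantioselective conjugate borylation of this β-substituted cyclic enone (B2pin2, [Cu(MeCN)4]PF6 as the monovalent copper source, LiOt-Bu, the QuinoxP* enantiomer that delivers the (R)-boronate, DMSO, rt) should give (R)-3-nonadecyl-3-(4,4,5,5-tetramethyl-1,3,2-dioxaborolan-2-yl)cyclohexan-1-one F5.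
- Oxidation with retention (NaBO3·4H2O, THF/H2O) should give (S)-3-hydroxy-3-nonadecylcyclohexan-1-one F6.
- Kinetic dianion formation on the side remote from the carbinol (LDA, 2.2 equiv, THF, −78 °C) and selenenylation with PhSeBr should give (5S)-5-hydroxy-5-nonadecyl-2-(phenylselanyl)cyclohexan-1-one F7.
- Its selenoxide (H2O2, pyridine, CH2Cl2, 0 °C) should undergo syn-elimination to 16.

Step 5. What may go wrong: over-oxidation at the C2 methylene by excess periodinane, closure of the half-oxidized hydroxy ketone to a lactol that loses water, cis-to-trans isomerization, or uncatalysed ring closure during work-up. The fallback brings C7 in at the ketone level as a ketal, so that only the allylic carbinol is oxidized at the end. It sets out from 4 and comes back at 13.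
- Buffered Dess–Martin oxidation of 4 should give the β,γ-alkynyl ketone tricos-1-yn-4-one F8, which is not chromatographed.
- Aprotic Noyori ketalization (MeOSiMe3, catalytic TMSOTf, CH2Cl2, −78 °C) should give 4,4-dimethoxytricos-1-yne F9.
- The operations of steps 2 to 4 (one equivalent of n-BuLi, phosphate-buffered quench) should then give in turn 5,5-dimethoxytetracos-2-ynal F10, allyl 3-hydroxy-7,7-dimethoxyhexacos-4-ynoate F11 and allyl (Z)-3-hydroxy-7,7-dimethoxyhexacos-4-enoate F12.
- A single Dess–Martin oxidation should give allyl (Z)-7,7-dimethoxy-3-oxohexacos-4-enoate F13.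
- Mild ketal hydrolysis (oxalic acid on wet silica gel, CH2Cl2, rt, or LiBF4 in wet MeCN) should release 13.

Step 7. What may go wrong: loss of water from the β-hydroxy ketone with aromatization, C-allylation of the enolate formed on decarboxylation, or conjugate addition of morpholine to the enone. The fallback replaces the transition-metal deallylation by enzymatic ester hydrolysis. It sets out from 14 and comes back at 16 by way of the same acid 15, and makes no new compound (F0). Pig liver esterase or immobilized Candida antarctica lipase B (pH 7 phosphate buffer, acetone as co-solvent, rt) should hydrolyse the allyl ester; the β-keto acid should then decarboxylate on its own at neutral pH without palladium or amine.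

**Further compounds**

F1 | step 6 | propyl 3,7-dihydroxyhexacosanoate | CCCCCCCCCCCCCCCCCCCC(O)CCCC(O)CC(=O)OCCC
F2 | step 6 | propyl 3,7-dioxohexacosanoate | CCCCCCCCCCCCCCCCCCCC(=O)CCCC(=O)CC(=O)OCCC
F3 | step 6 | propyl 2-nonadecyl-6-oxocyclohex-1-ene-1-carboxylate | CCCCCCCCCCCCCCCCCCCC1=C(C(=O)OCCC)C(=O)CCC1
F4 | step 6 | 3-nonadecylcyclohex-2-en-1-one | CCCCCCCCCCCCCCCCCCCC1=CC(=O)CCC1
F5 | step 6 | (R)-3-nonadecyl-3-(4,4,5,5-tetramethyl-1,3,2-dioxaborolan-2-yl)cyclohexan-1-one | CCCCCCCCCCCCCCCCCCC[C@]1(B2OC(C)(C)C(C)(C)O2)CCCC(=O)C1
F6 | step 6 | (S)-3-hydroxy-3-nonadecylcyclohexan-1-one | CCCCCCCCCCCCCCCCCCC[C@]1(O)CCCC(=O)C1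
F7 | step 6 | (5S)-5-hydroxy-5-nonadecyl-2-(phenylselanyl)cyclohexan-1-one | CCCCCCCCCCCCCCCCCCC[C@]1(O)CCC([Se]c2ccccc2)C(=O)C1
F8 | step 5 | tricos-1-yn-4-one | CCCCCCCCCCCCCCCCCCCC(=O)CC#C
F9 | step 5 | 4,4-dimethoxytricos-1-yne | CCCCCCCCCCCCCCCCCCCC(OC)(OC)CC#C
F10 | step 5 | 5,5-dimethoxytetracos-2-ynal | CCCCCCCCCCCCCCCCCCCC(OC)(OC)CC#CC=O
F11 | step 5 | allyl 3-hydroxy-7,7-dimethoxyhexacos-4-ynoate | CCCCCCCCCCCCCCCCCCCC(OC)(OC)CC#CC(O)CC(=O)OCC=C
F12 | step 5 | allyl (Z)-3-hydroxy-7,7-dimethoxyhexacos-4-enoate | CCCCCCCCCCCCCCCCCCCC(OC)(OC)C/C=C\C(O)CC(=O)OCC=C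
F13 | step 5 | allyl (Z)-7,7-dimethoxy-3-oxohexacos-4-enoate | CCCCCCCCCCCCCCCCCCCC(OC)(OC)C/C=C\C(=O)CC(=O)OCC=C
F0 | step 7 | none | none
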